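## Retrosynthetic overview
- Glabrol (7) has two aryl–prenyl C–C bonds, at C3′ and C8. Both are disconnected to aryl iodides (5) plus a prenyl radical equivalent, coupled by visible-light Ni/photoredox catalysis.
- The diiodide 5 comes from two sequential ortho-iodinations of (2S)-liquiritigenin (1). The B-ring 4-alkylphenol and the A-ring 7-phenolate differ strongly in reactivity, which allows the sequence.
- No ring is formed in this route. The chromanone and both arenes are already in 1, and the only stereocentre (C2, S) comes from 1 and is never touched.

Assumptions:
- (2S)-Liquiritigenin (1) is purchasable, as the licorice natural product.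
- Potassium prenyltrifluoroborate (6) is purchasable, or made in one routine step from prenyl-Bpin and KHF2.
- The target SMILES is the (S)-flavanone, which matches natural (–)-glabrol.

## Route

**Step 1**
Reactants: 1 (2S)-liquiritigenin; 2 iodine
Product: 3 (2S)-7-hydroxy-2-(4-hydroxyphenyl)-8-iodochroman-4-one
Conditions: I2 (1.05 equiv), NaHCO3 (2 equiv), THF/H2O 1:1, 0 °C → rt, 2 h
Reagents that add atoms: iodine, II
Why: Mild bicarbonate deprotonates only the acidic 7-OH (pKa ≈ 7.5, vinylogous acid) and leaves the 4′-OH (pKa ≈ 10) neutral. I2 therefore iodinates the A-ring phenolate ortho to O (electrophilic aromatic substitution). The C8 position, flanked by O7 and O1, is the usual site for Mannich, Duff and Fries-type substitution of 7-hydroxychromanones. C2 is untouched, and the 7-phenolate disfavours enolisation at C3, so racemisation is slow.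

**Step 2**
Reactants: 3; 4 N-iodosuccinimide
Product: 5 (2S)-7-hydroxy-2-(4-hydroxy-3-iodophenyl)-8-iodochroman-4-one
Conditions: NIS (1.05 equiv), p-TsOH (10 mol%), MeCN, 0 °C, 1 h
Reagents that add atoms: N-iodosuccinimide, O=C1CCC(=O)N1I
Why: Acid-catalysed NIS iodination of a 4-alkylphenol is ortho-selective and mono-selective at about one equivalent. The ring is far more nucleophilic than the acyl-deactivated 8-iodo A ring, and the para position is blocked. Stereochemistry is retained because no bond to C2 changes.

**Step 3**
Reactants: 5; 6 potassium prenyltrifluoroborate
Product: 7 glabrol, (2S)-7-hydroxy-2-[4-hydroxy-3-(3-methylbut-2-enyl)phenyl]-8-(3-methylbut-2-enyl)chroman-4-one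
Conditions: 6 (3.0 equiv), [Ir{dF(CF3)ppy}2(dtbbpy)]PF6 (2 mol%), NiCl2·glyme (10 mol%), dtbbpy (10 mol%), 2,6-lutidine (4 equiv), DMF (0.05 M), 450 nm blue LEDs, 25 °C, 24 h
Reagents that add atoms: potassium prenyltrifluoroborate, [K+].CC(C)=CC[B-](F)(F)F
Why: Proposed new method: the excited Ir(III) photocatalyst oxidises the allyl trifluoroborate to a prenyl radical and BF3, and Ni(0) inserts into the Ar–I bond. The prenyl radical is captured by Ar–Ni(II), and C–C reductive elimination at the unhindered primary terminus gives the linear (normal) prenyl arene. The Ir(II)/Ni(I) comproportionation closes a redox-neutral cycle, with no reductant or silane that would deiodinate the aryl iodides. The closest known reaction is metallaphotoredox coupling of alkyl trifluoroborates with aryl halides. The new elements are a prenyl partner, unprotected ortho-iodophenols including the hindered 8-iodo-7-hydroxychromanone, and two couplings in one pot. Visible light is not absorbed by the flavanone, which would photoracemise under UV, and conditions are only weakly basic. No bond to C2 is made or broken, so (S) is retained.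

## Compound list
1 | (2S)-liquiritigenin | Oc1ccc(cc1)[C@@H]1CC(=O)c2ccc(O)cc2O1 | starting material
2 | iodine | II | starting material (reagent)
3 | (2S)-7-hydroxy-2-(4-hydroxyphenyl)-8-iodochroman-4-one | Oc1ccc(cc1)[C@@H]1CC(=O)c2ccc(O)c(I)c2O1 | intermediate
4 | N-iodosuccinimide | O=C1CCC(=O)N1I | starting material (reagent)
5 | (2S)-7-hydroxy-2-(4-hydroxy-3-iodophenyl)-8-iodochroman-4-one | Oc1ccc(cc1I)[C@@H]1CC(=O)c2ccc(O)c(I)c2O1 | intermediate
6 | potassium prenyltrifluoroborate | [K+].CC(C)=CC[B-](F)(F)F | starting material (reagent)
7 | glabrol | CC(C)=CCc1cc([C@@H]2CC(=O)c3ccc(O)c(CC=C(C)C)c3O2)ccc1O | target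

**Total steps: 3. Longest linear sequence: 3.**

## Three steps most likely to fail
1. **Step 3 (proposed new method).** Double Ni/photoredox prenylation may stall at the hindered 8-iodide, give reverse-prenyl or prenyl-dimer products, or lose enantiopurity through phenol-radical-cation C2–O cleavage.
   - Fallback (known chemistry): Pd(PPh3)4-catalysed Stille coupling of 5 with prenyltributylstannane in DMF at 80 °C, which delivers linear prenylarenes.
2. **Step 1.** C8 versus C6 iodination may be poorly selective.
   - Fallback (different approach): Mitsunobu 7-O-allylation (allyl alcohol, PPh3, DIAD), then low-temperature BCl3-promoted ortho-Claisen to the 8-allyl compound, which is C8-selective for 7-allyloxychromanones. Cross-metathesis with 2-methyl-2-butene (Hoveyda–Grubbs II) then gives the 8-prenyl group. The B ring is then handled by Step 2 and a mono-coupling.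
3. **Step 2.** Over-iodination to the 3′,5′-diiodide, or competing A-ring reaction, would lower the yield.
   - Fallback (different handle): ortho-monobromination of 3 with NBS/i-Pr2NH, a known ortho-selective method, gives the 3′-bromo-8-iodo analogue. Its differentiated halides are then coupled sequentially, with the 8-iodide first and the 3′-bromide second, using known Ni/(TMS)3SiH metallaphotoredox alkyl-bromide coupling with prenyl bromide.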